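**Plan**
- Retrosynthesis: the O–CH3 bond on the C7 oxygen is cut first. Then the aryl–ketone bond C8–C1' and the C7–O bond are cut together, which leads to a C7≡C8 coumarin aryne and a carboxylic acid that already holds the whole side chain (C1' acid carbon, C2' enol isovalerate, C3' = CMe2).
- Enabling feature: on the benzene ring of the coumarin, the acyl group on C8 sits between O1-bearing C8a and oxygen-bearing C7. This adjacent C7–O / C8–acyl pair is what an aryne inserting into a carboxylic acid C–O bond produces.
- Forward: the 8-silyl-7-triflyloxycoumarin is made from umbelliferone in three steps. The enol-ester acid is made from sodium 3-methyl-2-oxobutanoate and isovaleryl chloride in three steps.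
- The two arms are joined in the aryne insertion and the freed 7-hydroxyl is methylated. Both rings are present from the start; none is formed.
- Stereochemistry: none to set. There is no stereocentre, and the C2'=C3' alkene carries two identical methyl groups.

Key step: step 7

Remark: the target is achiral, so "single enantiomer" is taken to mean this one compound and no asymmetric step is needed.

**Route**

Step 1
Reactants: 1 umbelliferone (7-hydroxycoumarin)
Product: 2 7-hydroxy-8-iodocoumarin
Conditions: I2 (1.0 equiv), KI, 20% aq. NH3, rt; acidify
Reagents that add atoms: iodine, II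
Why: Electrophilic aromatic iodination of the phenoxide: C8, ortho to the 7-oxygen and next to O1-bearing C8a, is the most nucleophilic ring position of umbelliferone, and one equivalent of iodine in aqueous ammonia is the established way to the 8-iodide.

Step 2
Reactants: 2 7-hydroxy-8-iodocoumarin
Product: 3 8-iodo-7-(trimethylsilyloxy)coumarin
Conditions: (Me3Si)2NH, THF, reflux; evaporate, use crude under argon
Reagents that add atoms: hexamethyldisilazane, C[Si](C)(C)N[Si](C)(C)C
Why: Phenol silylation by hexamethyldisilazane is driven by loss of ammonia and leaves only volatiles, so the moisture-sensitive aryl silyl ether can be used crude after evaporation.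

Step 3
Reactants: 3 8-iodo-7-(trimethylsilyloxy)coumarin
Product: 6 2-oxo-8-(trimethylsilyl)-2H-chromen-7-yl trifluoromethanesulfonate, via 8-lithio-7-(trimethylsilyloxy)coumarin 4 (not isolated), via lithium 8-(trimethylsilyl)coumarin-7-olate 5 (not isolated)
Conditions: n-BuLi (1.05 equiv), THF, −100 °C; then Tf2O, −100 → −78 °C
Reagents that add atoms: trifluoromethanesulfonic anhydride, O=S(=O)(OS(=O)(=O)C(F)(F)F)C(F)(F)F
Why: Iodine–lithium exchange at −100 °C should be faster than butyl addition to the lactone, and the weakly nucleophilic, doubly oxygen-flanked aryllithium 4 should be captured intramolecularly by the neighbouring O–SiMe3 group in a 1,3-O→C silyl shift (retro-Brook rearrangement) to phenoxide 5, which Tf2O sulfonylates in the same flask, as in the standard one-flask preparation of o-silylaryl triflates.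

Step 4
Reactants: 7 sodium 3-methyl-2-oxobutanoate
Product: 8 allyl 3-methyl-2-oxobutanoate
Conditions: allyl bromide, DMF, rt
Reagents that add atoms: allyl bromide, C=CCBr
Why: SN2 O-alkylation of a carboxylate salt with a reactive allylic bromide in a dipolar aprotic solvent; the allyl ester is chosen because it can later be removed under neutral conditions that an enol ester tolerates.

Step 5
Reactants: 8 allyl 3-methyl-2-oxobutanoate; 9 isovaleryl chloride (3-methylbutanoyl chloride)
Product: 10 allyl 3-methyl-2-(3-methylbutanoyloxy)but-2-enoate
Conditions: Et3N, DMAP (cat.), CH2Cl2, 0 °C → rt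
Reagents that add atoms: none
Why: Enol O-acylation of an α-keto ester: triethylamine enolises the only acidic position (the isopropyl methine next to the 1,2-dicarbonyl), the DMAP-derived acylpyridinium is captured on oxygen because C-acylation would have to build a quaternary carbon, and the two identical methyl groups leave no alkene geometry to control.

Step 6
Reactants: 10 allyl 3-methyl-2-(3-methylbutanoyloxy)but-2-enoate
Product: 11 3-methyl-2-(3-methylbutanoyloxy)but-2-enoic acid
Conditions: Pd(PPh3)4 (cat.), sodium p-toluenesulfinate, THF–MeOH, rt; cold dilute HCl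
Reagents that add atoms: none
Why: Tsuji–Trost deallylation: Pd(0) ionises the allyl ester to a π-allyl complex that the soft, non-basic sulfinate captures as a neutral sulfone, so the carboxylate is released without an amine or hydroxide that would cleave the enol ester.

Step 7
Reactants: 6 2-oxo-8-(trimethylsilyl)-2H-chromen-7-yl trifluoromethanesulfonate; 11 3-methyl-2-(3-methylbutanoyloxy)but-2-enoic acid
Product: 16 7-hydroxy-8-[3-methyl-2-(3-methylbutanoyloxy)but-2-enoyl]coumarin, via sodium enol-ester carboxylate 12 (not isolated), via 7,8-didehydrocoumarin 13 (not isolated), via C8-sodio aryl ester 14 (not isolated), via sodium 7-phenoxide ketone 15 (not isolated)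
Conditions: 11 (1.3 equiv), NaH (1.25 equiv), THF, 0 °C; then 6 (1.0 equiv), CsF (3 equiv), THF, sealed tube, 100 °C; cold 0.5 M HCl quench
Reagents that add atoms: none
Why: Fluoride removes the silyl group of 6 and triflate leaves, giving aryne 13, whose C7≡C8 bond is polarised by the inductively withdrawing ring oxygen on C8a (and by the enoate para to C7), so carboxylate 12 should add through oxygen at C7 and the charge should settle on C8 next to O1 (14). The C8 anion then attacks the carbonyl of the new aryl ester through a four-membered transition state (4-exo-trig), and the strained benzoxetene alkoxide collapses to the C8 ketone and the 7-phenoxide 15, so C7–O and C8–C1' are formed and no ring stays closed. The closest known reaction type is the insertion of arynes from o-silylaryl triflates into the C–O bond of carboxylic acids to give o-hydroxyaryl ketones, used here on a coumarin aryne and an enol-ester acid. Acyl transfer must outrun protonation of the aryl anion, which the preformed salt in an aprotic medium should secure because no acidic proton is present. The enol ester and the enone must also survive: the ketone-conjugated phenoxide 15 is a much weaker base and nucleophile than an enolate, and without a proton source its reversible oxa-Michael closure onto C3' cannot be fixed as a chromanone before the cold acidic quench. No stereocentre is formed.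

Step 8
Reactants: 16 7-hydroxy-8-[3-methyl-2-(3-methylbutanoyloxy)but-2-enoyl]coumarin
Product: 17 exotimarin H (7-methoxy-8-[3-methyl-2-(3-methylbutanoyloxy)but-2-enoyl]coumarin)
Conditions: MeI (excess), K2CO3, DMF, 0 °C → rt
Reagents that add atoms: iodomethane, CI
Why: Williamson-type O-methylation of an acidic, ketone-conjugated phenol with iodomethane and carbonate in DMF is fast at room temperature and irreversible, so it should outpace the reversible 6-endo oxa-Michael closure of the phenoxide onto C3' and leave the enol ester and the lactone untouched.

**Compound list**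

1 | umbelliferone (7-hydroxycoumarin) | O=c1ccc2ccc(O)cc2o1 | starting material
2 | 7-hydroxy-8-iodocoumarin | O=c1ccc2ccc(O)c(I)c2o1 | intermediate
3 | 8-iodo-7-(trimethylsilyloxy)coumarin | C[Si](C)(C)Oc1ccc2ccc(=O)oc2c1I | intermediate
4 | 8-lithio-7-(trimethylsilyloxy)coumarin (not isolated) | C[Si](C)(C)Oc1ccc2ccc(=O)oc2c1[Li] | intermediate
5 | lithium 8-(trimethylsilyl)coumarin-7-olate (not isolated) | C[Si](C)(C)c1c([O-])ccc2ccc(=O)oc12.[Li+] | intermediate
6 | 2-oxo-8-(trimethylsilyl)-2H-chromen-7-yl trifluoromethanesulfonate | C[Si](C)(C)c1c(OS(=O)(=O)C(F)(F)F)ccc2ccc(=O)oc12 | intermediate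
7 | sodium 3-methyl-2-oxobutanoate | CC(C)C(=O)C(=O)[O-].[Na+] | starting material
8 | allyl 3-methyl-2-oxobutanoate | CC(C)C(=O)C(=O)OCC=C | intermediate
9 | isovaleryl chloride (3-methylbutanoyl chloride) | CC(C)CC(=O)Cl | starting material
10 | allyl 3-methyl-2-(3-methylbutanoyloxy)but-2-enoate | CC(C)CC(=O)OC(C(=O)OCC=C)=C(C)C | intermediate
11 | 3-methyl-2-(3-methylbutanoyloxy)but-2-enoic acid | CC(C)CC(=O)OC(C(=O)O)=C(C)C | intermediate
12 | sodium 3-methyl-2-(3-methylbutanoyloxy)but-2-enoate (not isolated) | CC(C)CC(=O)OC(C(=O)[O-])=C(C)C.[Na+] | intermediate
13 | 7,8-didehydrocoumarin, the C7≡C8 aryne (not isolated) | O=C1C=CC2=C(O1)C#CC=C2 | intermediate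
14 | sodium 7-[3-methyl-2-(3-methylbutanoyloxy)but-2-enoyloxy]-2-oxo-2H-chromen-8-ide (not isolated) | CC(C)CC(=O)OC(=C(C)C)C(=O)Oc1ccc2ccc(=O)oc2[c-]1.[Na+] | intermediate
15 | sodium 8-[3-methyl-2-(3-methylbutanoyloxy)but-2-enoyl]-2-oxo-2H-chromen-7-olate (not isolated) | CC(C)CC(=O)OC(C(=O)c1c([O-])ccc2ccc(=O)oc12)=C(C)C.[Na+] | intermediate
16 | 7-hydroxy-8-[3-methyl-2-(3-methylbutanoyloxy)but-2-enoyl]coumarin | CC(C)CC(=O)OC(C(=O)c1c(O)ccc2ccc(=O)oc12)=C(C)C | intermediate
17 | exotimarin H | COc1ccc2ccc(=O)oc2c1C(=O)C(OC(=O)CC(C)C)=C(C)C | target

**Totals**
Total step count: 8. Longest linear sequence: 5 steps (1 → 2 → 3 → 6 → 16 → 17, or equally 7 → 8 → 10 → 11 → 16 → 17).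

**Steps most likely to fail**

Step 7 (aryne insertion). The aryl anion may be protonated before acyl transfer, so that only O-arylation occurs. Fluoride or the phenoxide may also strip the isovaleryl group, or the product phenoxide may consume the aryne. The fallback drops the aryne and builds the side chain on the iodide. It sets out from 2. O-Methylation (MeI, K2CO3, acetone) should give 8-iodo-7-methoxycoumarin F1. Sonogashira coupling with 3-methylbut-1-yne (PdCl2(PPh3)2, CuI, Et3N, DMF, sealed tube, 60 °C) should give 7-methoxy-8-(3-methylbut-1-yn-1-yl)coumarin F2. Palladium(II)-catalysed oxidation of the aryl alkyl alkyne in DMSO (PdCl2 cat., 120–140 °C) should give the 1,2-dione 7-methoxy-8-(3-methyl-2-oxobutanoyl)coumarin F3. Its only enolisable position is the isopropyl methine, so O-acylation with 9 (Et3N, DMAP, CH2Cl2) should give the enol isovalerate, and the fallback returns to the route at 17.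

Step 3 (exchange, silyl shift, triflation). Butyllithium or the aryllithium may add to the lactone carbonyl or to C4 before the silyl shift, or the O-silyl group may be lost so that no C–Si bond forms. The fallback puts silicon on C8 by catalysis instead of an organolithium. It sets out from 2. Alkylation with 4-methoxybenzyl chloride (K2CO3, DMF) should give 8-iodo-7-(4-methoxybenzyloxy)coumarin F4. Palladium-catalysed silylation of the aryl iodide with hexamethyldisilane (Pd2(dba)3, bulky biarylphosphine, LiOAc, DMF, 100 °C) should give 7-(4-methoxybenzyloxy)-8-(trimethylsilyl)coumarin F5. Oxidative removal of the benzyl ether (DDQ, CH2Cl2/H2O) should give 7-hydroxy-8-(trimethylsilyl)coumarin F6. Triflation (Tf2O, pyridine, CH2Cl2, 0 °C) returns to the route at 6.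

Step 8 (methylation). The free or deprotonated o-hydroxyaryl enone may close by oxa-Michael addition onto C3' to a dimethylchromanone during isolation of 16 or under carbonate, and the enol ester may be cleaved by base. The fallback never liberates the phenol. It sets out from 6 and 11: step 7 is run as written, but the solution of phenoxide 15 is cooled and treated with DMF and iodomethane instead of acid. This three-component variant should alkylate the phenoxide in the flask and returns at 17. It makes no new compound.

**Further compounds**

F1 | step 7 | 8-iodo-7-methoxycoumarin | COc1ccc2ccc(=O)oc2c1I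
F2 | step 7 | 7-methoxy-8-(3-methylbut-1-yn-1-yl)coumarin | COc1ccc2ccc(=O)oc2c1C#CC(C)C
F3 | step 7 | 7-methoxy-8-(3-methyl-2-oxobutanoyl)coumarin | COc1ccc2ccc(=O)oc2c1C(=O)C(=O)C(C)C
F4 | step 3 | 8-iodo-7-(4-methoxybenzyloxy)coumarin | COc1ccc(COc2ccc3ccc(=O)oc3c2I)cc1
F5 | step 3 | 7-(4-methoxybenzyloxy)-8-(trimethylsilyl)coumarin | COc1ccc(COc2ccc3ccc(=O)oc3c2[Si](C)(C)C)cc1
F6 | step 3 | 7-hydroxy-8-(trimethylsilyl)coumarin | C[Si](C)(C)c1c(O)ccc2ccc(=O)oc12
F0 | step 8 | none | none
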